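**Plan**

- Feature: the two pyranone rings share a 1,4-diketone, C4(=O)–C3–C3''–C4''(=O), and each of C3 and C3'' is tied through C2–O1 (C2''–O1'') to the benzo ring that bears C4 (C4''). With a C3≡C3'' triple bond the silylated target is therefore an isomer of a bis(2-formylaryl) ether of a 1,4-diarylbut-2-yne-1,4-diol.
- Retrosynthesis: the 7- and 7''-O-silyl groups come off last; C4–C3 and C4''–C3'' are cut together (two acyl-anion additions to one alkyne); then both aryl C8a–O1 bonds (fluoride displacement); then C2–C3 and C2''–C3'' (alkynyl additions to 4-methoxybenzaldehyde).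
- Forward: the C2–C3≡C3''–C2'' chain is built by two catalyst-controlled alkynylations, two formyl aryl ether arms are attached, and one carbene-catalysed step closes the first pyranone ring (6-exo-dig) and then the second (6-exo-trig); desilylation ends the route.
- Stereochemistry: C2 and C2'' come from the two (S)-1,1'-bi-2-naphthol/Ti(OiPr)4 alkynylations and no bond to them is broken afterwards (R in the diol reads S in the flavanone only because CIP ranks change). C3 and C3'' are α-keto centres expected to settle trans to the neighbouring aryl groups under thermodynamic control.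

Key step: step 9

Numbering: flavanone numbering is used throughout, the second unit carrying double primes, also in open-chain precursors.
Assumption: (S)-1,1'-bi-2-naphthol with Ti(OiPr)4 is taken to direct the alkynyl group to the Si face of the aryl aldehyde, as in the related dialkylzinc additions, which gives the (R)-carbinol; should adduct 4 prove to be (S), the (R)-ligand is used in steps 1 and 4 and nothing else changes.

**Route**

Step 1
Reactants: 1 4-methoxybenzaldehyde; 2 ethynyltrimethylsilane
Product: 4 (R)-1-(4-methoxyphenyl)-3-(trimethylsilyl)prop-2-yn-1-ol, via ethyl[(trimethylsilyl)ethynyl]zinc 3 (not isolated)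
Conditions: 2 (2.2 equiv), ZnEt2 (2 equiv), Cy2NH (5 mol %), (S)-1,1'-bi-2-naphthol (20 mol %), Et2O, rt; Ti(OiPr)4 (50 mol %); then 1, rt
Reagents that add atoms: none
Why: Binaphthol–titanium-catalysed asymmetric alkynylzinc addition to an aromatic aldehyde, a substrate class for which this catalyst is well established; delivery to the Si face under the (S)-ligand sets the carbinol carbon (future C2) as R.

Step 2
Reactants: 4 (R)-1-(4-methoxyphenyl)-3-(trimethylsilyl)prop-2-yn-1-ol
Product: 5 (R)-tert-butyl{[1-(4-methoxyphenyl)-3-(trimethylsilyl)prop-2-yn-1-yl]oxy}dimethylsilane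
Conditions: TBSCl, imidazole, DMF, rt
Reagents that add atoms: tert-butyldimethylsilyl chloride, CC(C)(C)[Si](C)(C)Cl
Why: Standard silylation of a secondary alcohol, which masks the hydroxyl group so that it cannot bind zinc or titanium in step 4; the stereocentre is not touched.

Step 3
Reactants: 5 (R)-tert-butyl{[1-(4-methoxyphenyl)-3-(trimethylsilyl)prop-2-yn-1-yl]oxy}dimethylsilane
Product: 6 (S)-tert-butyl{[1-(4-methoxyphenyl)prop-2-yn-1-yl]oxy}dimethylsilane (same arrangement in space as 5; the descriptor changes because a terminal ethynyl group ranks below aryl)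
Conditions: K2CO3 (0.2 equiv), MeOH, 0 °C to rt
Reagents that add atoms: none
Why: Methanolysis of the alkynyl C–Si bond (protodesilylation) is far faster than cleavage of the secondary O-silyl ether, so only the alkyne terminus is freed.

Step 4
Reactants: 6 (S)-tert-butyl{[1-(4-methoxyphenyl)prop-2-yn-1-yl]oxy}dimethylsilane; 1 4-methoxybenzaldehyde
Product: 8 (1R,4R)-4-[(tert-butyldimethylsilyl)oxy]-1,4-bis(4-methoxyphenyl)but-2-yn-1-ol, via alkynyl(ethyl)zinc reagent 7 (not isolated)
Conditions: 6 (1.5 equiv), ZnEt2 (1.5 equiv), Cy2NH (5 mol %), (S)-1,1'-bi-2-naphthol (20 mol %), Et2O, rt; Ti(OiPr)4 (50 mol %); then 1, rt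
Reagents that add atoms: none
Why: A second binaphthol–titanium alkynylzinc addition in which the catalyst, not the remote silyloxy centre, should fix the new carbinol (future C2'') as R; the (1R,4S) diastereomer, which also collects stereochemical leakage from step 1 by statistical amplification, is removable by chromatography.

Step 5
Reactants: 8 (1R,4R)-4-[(tert-butyldimethylsilyl)oxy]-1,4-bis(4-methoxyphenyl)but-2-yn-1-ol
Product: 9 (1R,4R)-1,4-bis(4-methoxyphenyl)but-2-yne-1,4-diol
Conditions: Bu4NF, THF, 0 °C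
Reagents that add atoms: none
Why: Fluoride cleavage of the silyl ether under non-acidic conditions, which avoids ionisation of the 4-methoxybenzylic propargylic carbinols.

Step 6
Reactants: 10 3-fluoro-5-methoxyphenol
Product: 11 (3-fluoro-5-methoxyphenoxy)triisopropylsilane
Conditions: TIPSCl, imidazole, DMF, rt
Reagents that add atoms: triisopropylsilyl chloride, CC(C)[Si](Cl)(C(C)C)C(C)C
Why: Standard phenol silylation; the bulky, non-coordinating silyl ether also shields both ring positions next to it in the following metalation.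

Step 7
Reactants: 11 (3-fluoro-5-methoxyphenoxy)triisopropylsilane
Product: 13 2-fluoro-6-methoxy-4-[(triisopropylsilyl)oxy]benzaldehyde, via aryllithium 12 (not isolated)
Conditions: n-BuLi, THF, −78 °C; DMF, −78 to 0 °C; then H2O
Reagents that add atoms: N,N-dimethylformamide, CN(C)C=O
Why: Directed ortho-metalation at the ring position flanked by fluorine and methoxy (the most acidic C–H, with the methoxy group coordinating lithium), followed by formylation; −78 °C prevents loss of LiF to an aryne.

Step 8
Reactants: 9 (1R,4R)-1,4-bis(4-methoxyphenyl)but-2-yne-1,4-diol; 13 2-fluoro-6-methoxy-4-[(triisopropylsilyl)oxy]benzaldehyde (two equivalents react)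
Product: 15 2,2'-{[(1R,4R)-1,4-bis(4-methoxyphenyl)but-2-yne-1,4-diyl]bis(oxy)}bis{6-methoxy-4-[(triisopropylsilyl)oxy]benzaldehyde}, via mono(aryl ether) alkoxide 14 (not isolated)
Conditions: NaH (2.2 equiv), THF, 0 °C; then 13 (2.4 equiv), THF/DMF, 0 °C to rt
Reagents that add atoms: none
Why: Nucleophilic aromatic substitution of fluoride ortho to the formyl group (Meisenheimer adduct stabilised by the aldehyde, both donor groups meta to the reacting carbon); the bond formed is aryl C8a–O1, so the carbinol configuration is retained.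

Step 9
Reactants: 15 2,2'-{[(1R,4R)-1,4-bis(4-methoxyphenyl)but-2-yne-1,4-diyl]bis(oxy)}bis{6-methoxy-4-[(triisopropylsilyl)oxy]benzaldehyde}
Product: 17 (2S,3R,2''S,3''R)-5,5''-dimethoxy-2,2''-bis(4-methoxyphenyl)-7,7''-bis[(triisopropylsilyl)oxy]-3,3''-bichroman-4,4''-dione, via (E)-3-alkylidenechroman-4-one aldehyde 16 (not isolated)
Conditions: 3-mesityl-5,6,7,8-tetrahydro-4H-cyclohepta[d]thiazol-3-ium perchlorate (20 mol %), K2CO3 (40 mol %), THF, 70 °C
Reagents that add atoms: none
Why: Proposed new method: the thiazol-2-ylidene adds to one formyl group to give a Breslow intermediate whose nucleophilic carbon C4 bonds to alkyne carbon C3 while its O–H proton passes to C3'' (concerted, Conia-ene-like syn addition), releasing the carbene and leaving the (E)-enone 16; the second formyl group, activated in the same way, then adds through C4'' to the enone β-carbon C3'' and the resulting enol is protonated at C3. The closest known reaction type is the carbene-catalysed intramolecular hydroacylation of unactivated alkynes in O-propargyl salicylaldehydes and its cascade with an intermolecular Stetter reaction; new here are the intramolecular second stage on the same alkyne, an alkyne without aryl substituent and formyl groups flanked by two oxygen substituents. The first pyranone ring closes 6-exo-dig (C4 onto C3) and the second 6-exo-trig (C4'' onto C3''). C3'' is set in the Stetter bond formation and C3 in the final protonation, each beside a fixed centre (C2'' and C2) and each α to a ketone, so K2CO3 at 70 °C should equilibrate both to the 2,3-trans diequatorial arrangement, which with the untouched C2 and C2'' gives the (2S,3R,2''S,3''R) isomer. The step needs exo rather than 7-endo attack and addition to carbon rather than benzoin coupling; the short O1–C2 tether, which brings only C3 (then C3'') within reach of the acyl-anion carbon, and the two ortho substituents, which hinder aldehyde–aldehyde coupling, should secure this. A small thiazolium carbene and a weak heterogeneous base are chosen to reach the hindered aldehydes while limiting propargyl–allenyl isomerisation and retro-oxa-Michael opening of the product.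

Step 10
Reactants: 17 (2S,3R,2''S,3''R)-5,5''-dimethoxy-2,2''-bis(4-methoxyphenyl)-7,7''-bis[(triisopropylsilyl)oxy]-3,3''-bichroman-4,4''-dione
Product: 19 4',4''',5,5''-tetramethylchamaejasmin, (2S,3R,2''S,3''R)-7,7''-dihydroxy-5,5''-dimethoxy-2,2''-bis(4-methoxyphenyl)-3,3''-bichroman-4,4''-dione, via mono(triisopropylsilyl) ether 18 (not isolated)
Conditions: Bu4NF, AcOH (1:1), THF, 0 °C
Reagents that add atoms: none
Why: Fluoride cleavage of the two aryl silyl ethers, buffered with acetic acid so that neither C3 epimerisation nor retro-oxa-Michael ring opening is triggered.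

**Compound list**

1 | 4-methoxybenzaldehyde | COc1ccc(C=O)cc1 | starting material
2 | ethynyltrimethylsilane | C#C[Si](C)(C)C | starting material
3 | ethyl[(trimethylsilyl)ethynyl]zinc (not isolated) | CC[Zn]C#C[Si](C)(C)C | intermediate
4 | (R)-1-(4-methoxyphenyl)-3-(trimethylsilyl)prop-2-yn-1-ol | COc1ccc([C@@H](O)C#C[Si](C)(C)C)cc1 | intermediate
5 | (R)-tert-butyl{[1-(4-methoxyphenyl)-3-(trimethylsilyl)prop-2-yn-1-yl]oxy}dimethylsilane | COc1ccc([C@@H](O[Si](C)(C)C(C)(C)C)C#C[Si](C)(C)C)cc1 | intermediate
6 | (S)-tert-butyl{[1-(4-methoxyphenyl)prop-2-yn-1-yl]oxy}dimethylsilane | COc1ccc([C@@H](O[Si](C)(C)C(C)(C)C)C#C)cc1 | intermediate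
7 | ethyl{(3R)-3-[(tert-butyldimethylsilyl)oxy]-3-(4-methoxyphenyl)prop-1-yn-1-yl}zinc (not isolated) | CC[Zn]C#C[C@H](O[Si](C)(C)C(C)(C)C)c1ccc(OC)cc1 | intermediate
8 | (1R,4R)-4-[(tert-butyldimethylsilyl)oxy]-1,4-bis(4-methoxyphenyl)but-2-yn-1-ol | COc1ccc([C@@H](O)C#C[C@H](O[Si](C)(C)C(C)(C)C)c2ccc(OC)cc2)cc1 | intermediate
9 | (1R,4R)-1,4-bis(4-methoxyphenyl)but-2-yne-1,4-diol | COc1ccc([C@@H](O)C#C[C@H](O)c2ccc(OC)cc2)cc1 | intermediate
10 | 3-fluoro-5-methoxyphenol | COc1cc(O)cc(F)c1 | starting material
11 | (3-fluoro-5-methoxyphenoxy)triisopropylsilane | COc1cc(F)cc(O[Si](C(C)C)(C(C)C)C(C)C)c1 | intermediate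
12 | {2-fluoro-6-methoxy-4-[(triisopropylsilyl)oxy]phenyl}lithium (not isolated) | [Li]c1c(F)cc(O[Si](C(C)C)(C(C)C)C(C)C)cc1OC | intermediate
13 | 2-fluoro-6-methoxy-4-[(triisopropylsilyl)oxy]benzaldehyde | COc1cc(O[Si](C(C)C)(C(C)C)C(C)C)cc(F)c1C=O | intermediate
14 | 2-{[(1R,4R)-4-hydroxy-1,4-bis(4-methoxyphenyl)but-2-yn-1-yl]oxy}-6-methoxy-4-[(triisopropylsilyl)oxy]benzaldehyde, present as its sodium alkoxide (not isolated) | COc1ccc([C@@H](O)C#C[C@H](Oc2cc(O[Si](C(C)C)(C(C)C)C(C)C)cc(OC)c2C=O)c2ccc(OC)cc2)cc1 | intermediate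
15 | 2,2'-{[(1R,4R)-1,4-bis(4-methoxyphenyl)but-2-yne-1,4-diyl]bis(oxy)}bis{6-methoxy-4-[(triisopropylsilyl)oxy]benzaldehyde} | COc1ccc([C@@H](Oc2cc(O[Si](C(C)C)(C(C)C)C(C)C)cc(OC)c2C=O)C#C[C@H](Oc2cc(O[Si](C(C)C)(C(C)C)C(C)C)cc(OC)c2C=O)c2ccc(OC)cc2)cc1 | intermediate
16 | (2R,3E)-3-{(2S)-2-[2-formyl-3-methoxy-5-(triisopropylsilyloxy)phenoxy]-2-(4-methoxyphenyl)ethylidene}-5-methoxy-2-(4-methoxyphenyl)-7-[(triisopropylsilyl)oxy]chroman-4-one (not isolated; C2 and C2'' unchanged in space, descriptors follow CIP ranks) | COc1ccc([C@H]2Oc3cc(O[Si](C(C)C)(C(C)C)C(C)C)cc(OC)c3C(=O)/C2=C/[C@H](Oc2cc(O[Si](C(C)C)(C(C)C)C(C)C)cc(OC)c2C=O)c2ccc(OC)cc2)cc1 | intermediate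
17 | (2S,3R,2''S,3''R)-5,5''-dimethoxy-2,2''-bis(4-methoxyphenyl)-7,7''-bis[(triisopropylsilyl)oxy]-3,3''-bichroman-4,4''-dione | COc1ccc([C@H]2Oc3cc(O[Si](C(C)C)(C(C)C)C(C)C)cc(OC)c3C(=O)[C@@H]2[C@H]2C(=O)c3c(OC)cc(O[Si](C(C)C)(C(C)C)C(C)C)cc3O[C@@H]2c2ccc(OC)cc2)cc1 | intermediate
18 | (2S,3R,2''S,3''R)-7-hydroxy-5,5''-dimethoxy-2,2''-bis(4-methoxyphenyl)-7''-[(triisopropylsilyl)oxy]-3,3''-bichroman-4,4''-dione (not isolated) | COc1ccc([C@H]2Oc3cc(O)cc(OC)c3C(=O)[C@@H]2[C@H]2C(=O)c3c(OC)cc(O[Si](C(C)C)(C(C)C)C(C)C)cc3O[C@@H]2c2ccc(OC)cc2)cc1 | intermediate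
19 | 4',4''',5,5''-tetramethylchamaejasmin, (2S,3R,2''S,3''R)-7,7''-dihydroxy-5,5''-dimethoxy-2,2''-bis(4-methoxyphenyl)-3,3''-bichroman-4,4''-dione | COc1ccc([C@H]2Oc3cc(O)cc(OC)c3C(=O)[C@@H]2[C@H]2C(=O)c3c(OC)cc(O)cc3O[C@@H]2c2ccc(OC)cc2)cc1 | target

**Summary**

Total step count: 10. Longest linear sequence: 8 steps (steps 1–5, then 8–10); steps 6–7 form the second branch.

Steps most likely to fail:

1. Step 9 (the new carbene cascade). Carbene addition to the doubly ortho-substituted, electron-rich formyl groups may be too slow, the base may isomerise the propargylic ethers to allenyl ethers, the sequence may stall after the first ring, or the product rings may open by retro-oxa-Michael reaction with loss of C2 integrity. Fallback by known acyl-radical chemistry, setting out from 15 and returning at 17: Pinnick oxidation (NaClO2, NaH2PO4, 2-methylbut-2-ene, t-BuOH/H2O) should give the dicarboxylic acid F1, and PhSeSePh/PBu3 the bis(Se-phenyl selenoester) F2. Slow addition of Bu3SnH with azobisisobutyronitrile in benzene at 80 °C would then generate an aroyl radical that cyclises 6-exo-dig onto the alkyne; hydrogen transfer gives the enone selenoester F3 (not isolated), whose second aroyl radical adds 6-exo-trig to the enone β-carbon (Giese-type). Brief Et3N treatment to bring C3 and C3'' to the trans,trans arrangement would deliver 17.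

2. Step 8 (double fluoride displacement). The alkoxide may attack silicon (loss or migration of the silyl group) or the formyl group (hemiacetal formation, hydride transfer from the carbinol), and the second substitution may lag, leaving the mono-ether. Fallback with a nitrile as activating group, setting out from 11 and returning at 15: the aryllithium 12 is quenched with 4-methylbenzenesulfonyl cyanide to give 2-fluoro-6-methoxy-4-[(triisopropylsilyl)oxy]benzonitrile F4. This more strongly activated partner, which has no carbonyl group to intercept the alkoxide, reacts with the disodium salt of 9 (NaH, THF, 0 °C) through the mono-ether hydroxy nitrile F5 (not isolated) to the bis(nitrile) bis-ether F6. Reduction with i-Bu2AlH in toluene at −78 °C and mild aqueous hydrolysis of the aldimine would give 15.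

3. Step 4 (second alkynylation). Zincation and addition of the hindered silyloxy alkyne may be sluggish, and incomplete catalyst control would divert material into the (1R,4S) diastereomer. Fallback by reduction instead of addition, setting out from 1 and returning at 9: the bis(bromomagnesium) acetylide made from ethynylmagnesium bromide and EtMgBr adds to 1 through the O,C-bis(bromomagnesium) derivative of 1-(4-methoxyphenyl)prop-2-yn-1-ol F7 (not isolated) to give 1,4-bis(4-methoxyphenyl)but-2-yne-1,4-diol as a stereoisomer mixture F8. MnO2 in CH2Cl2 oxidises it to 1,4-bis(4-methoxyphenyl)but-2-yne-1,4-dione F9. Midland reduction with B-(3-pinanyl)-9-borabicyclo[3.3.1]nonane from (+)-α-pinene in THF at rt, with the alkynyl group as the small substituent, should proceed through (4R)-4-hydroxy-1,4-bis(4-methoxyphenyl)but-2-yn-1-one F10 (not isolated) to 9. The meso diol is removed by chromatography, and the double reduction amplifies the enantiomeric purity statistically.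

Further compounds
F1 | step 9 | 2,2'-{[(1R,4R)-1,4-bis(4-methoxyphenyl)but-2-yne-1,4-diyl]bis(oxy)}bis{6-methoxy-4-[(triisopropylsilyl)oxy]benzoic acid} | COc1ccc([C@@H](Oc2cc(O[Si](C(C)C)(C(C)C)C(C)C)cc(OC)c2C(=O)O)C#C[C@H](Oc2cc(O[Si](C(C)C)(C(C)C)C(C)C)cc(OC)c2C(=O)O)c2ccc(OC)cc2)cc1
F2 | step 9 | bis(Se-phenyl) selenoester of F1 | COc1ccc([C@@H](Oc2cc(O[Si](C(C)C)(C(C)C)C(C)C)cc(OC)c2C(=O)[Se]c2ccccc2)C#C[C@H](Oc2cc(O[Si](C(C)C)(C(C)C)C(C)C)cc(OC)c2C(=O)[Se]c2ccccc2)c2ccc(OC)cc2)cc1
F3 | step 9 | Se-phenyl selenoester analogue of 16, alkene geometry not defined | COc1ccc([C@H]2Oc3cc(O[Si](C(C)C)(C(C)C)C(C)C)cc(OC)c3C(=O)C2=C[C@H](Oc2cc(O[Si](C(C)C)(C(C)C)C(C)C)cc(OC)c2C(=O)[Se]c2ccccc2)c2ccc(OC)cc2)cc1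
F4 | step 8 | 2-fluoro-6-methoxy-4-[(triisopropylsilyl)oxy]benzonitrile | COc1cc(O[Si](C(C)C)(C(C)C)C(C)C)cc(F)c1C#N
F5 | step 8 | 2-{[(1R,4R)-4-hydroxy-1,4-bis(4-methoxyphenyl)but-2-yn-1-yl]oxy}-6-methoxy-4-[(triisopropylsilyl)oxy]benzonitrile | COc1ccc([C@@H](O)C#C[C@H](Oc2cc(O[Si](C(C)C)(C(C)C)C(C)C)cc(OC)c2C#N)c2ccc(OC)cc2)cc1
F6 | step 8 | 2,2'-{[(1R,4R)-1,4-bis(4-methoxyphenyl)but-2-yne-1,4-diyl]bis(oxy)}bis{6-methoxy-4-[(triisopropylsilyl)oxy]benzonitrile} | COc1ccc([C@@H](Oc2cc(O[Si](C(C)C)(C(C)C)C(C)C)cc(OC)c2C#N)C#C[C@H](Oc2cc(O[Si](C(C)C)(C(C)C)C(C)C)cc(OC)c2C#N)c2ccc(OC)cc2)cc1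
F7 | step 4 | O,C-bis(bromomagnesium) derivative of racemic 1-(4-methoxyphenyl)prop-2-yn-1-ol | COc1ccc(C(O[Mg]Br)C#C[Mg]Br)cc1
F8 | step 4 | 1,4-bis(4-methoxyphenyl)but-2-yne-1,4-diol, mixture of racemic and meso forms | COc1ccc(C(O)C#CC(O)c2ccc(OC)cc2)cc1
F9 | step 4 | 1,4-bis(4-methoxyphenyl)but-2-yne-1,4-dione | COc1ccc(C(=O)C#CC(=O)c2ccc(OC)cc2)cc1
F10 | step 4 | (4R)-4-hydroxy-1,4-bis(4-methoxyphenyl)but-2-yn-1-one | COc1ccc([C@@H](O)C#CC(=O)c2ccc(OC)cc2)cc1
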